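## Structural features

The target is a 1,4-di(indol-3-yl)benzene. The central benzene ring is fully substituted: four methoxy groups sit on C2, C3, C5 and C6, and the C3 atoms of two different indoles sit para to each other on C1 and C4. One indole carries a methoxy group on C6, the other a free hydroxyl on C5. There is no stereocentre, and because each aryl–indole axis is flanked by two identical methoxy groups no axial chirality can arise, so the problem is one of constitution only. The fragile parts are the two free indole N–H groups, the oxidation-prone 5-hydroxyindole and the electron-rich tetramethoxy core, which rule out strong oxidants and strong Lewis acids late in the route. The real difficulty is twofold: both aryl–indole bonds lie between two ortho methoxy groups, and the symmetric core must be desymmetrised so that two indoles differing in one oxygen substituent end up para. The key step exploits the benzo ring of the 6-methoxyindole. Its atoms C4 and C7 map onto the diene termini of a pyrrole-fused 2-pyranone, and C5 and C6 map onto the two carbons of a ketene acetal, whose acetal carbon delivers the C6 methoxy group at the right oxidation level. That turns the problem into the synthesis of a 4-arylpyrrole with a formyl group on C3 and an acetic acid chain on C2.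

## Logic of the disconnections

26 to 25: the O–CH2Ph bond is cut. The phenol stays masked as a benzyl ether through all basic, organometallic and acylating steps. The forward step must be a neutral hydrogenolysis that leaves two indoles untouched.

25 to 24: the two N–S bonds are cut. Sulfonyl groups on both nitrogens survive amide bases, aluminium hydride, trifluoroacetic acid and heat, and they make the diene of the key step electron-poor. The forward step must remove both without touching the benzyl ether.

24 to 20 and 21: the C4–C5 and C6–C7 bonds of the methoxyindole are cut. This removes a whole ring and the methoxy group in one operation and leaves a pyrrole-fused pyranone and a two-carbon ketene acetal. The forward step must add in one orientation only, and 20 must live long enough to be trapped.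

20 to 18 (through 19): the enol-lactone C4–O5 bond is cut and the acid is traced to its tert-butyl ester. The o-quinoid ring system returns to a stable aromatic pyrrole carrying a formyl group and an acetic ester. The forward step needs acidolysis and dehydration that spare the benzyl ether and the sulfonamides.

18 to 17: no skeletal bond is cut; the formyl group is traced to a nitrile. The nitrile is the activating group of the pyrrole synthesis and the acidifying group for metalation, and one hydride equivalent converts it to the aldehyde. The forward step must reduce the nitrile and spare the ester.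

17 to 15 and 16: the pyrrole C2–CH2 bond is cut. The two-carbon chain comes from a commercial zinc ester enolate. The forward step needs a halide at C2 and nowhere else.

15 to 13: the C2–I bond is cut. C2–H lies between the sulfonylated nitrogen and the nitrile, so deprotonation should find it. The forward step must prefer this site over C5–H of the pyrrole and C2–H of the sulfonylindole.

13 to 12: the pyrrole N–S bond is cut; this is a plain N-sulfonylation in the forward sense.

12 to 10 and 11: the pyrrole C2–C3 and C4–C5 bonds are cut. The whole pyrrole ring, with the nitrile next to the aryl group, comes from an aryl acrylonitrile and an isocyanide in one step. The forward step needs conjugate addition to a β-carbon that carries a doubly ortho-substituted aryl group.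

10 to 8 and 9: the aryl–vinyl bond is cut. The forward Heck reaction must achieve oxidative addition at a hindered, electron-rich aryl bromide.

8 to 2 and 5: the bond between the central ring and indole C3 is cut. Exchange of one bromine of 2 for a metal desymmetrises the core exactly once. The forward coupling must react at C–I much faster than at the remaining C–Br.

5 to 3, and 2 to 1: the C3–I and N–S bonds of 5 and the two C–Br bonds of 2 are cut. Both are simple electrophilic substitutions at the only reactive positions.

## Other disconnections considered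

Alternative 1: The cut is through N1–C2 and C3–C3a of the 6-methoxyindole, so its pyrrole ring is made last. In the forward sense 2-iodo-5-methoxyaniline A3 and the silylalkyne A2 would undergo a Larock heteroannulation (Pd(OAc)2, Na2CO3, LiCl) to give the 2-silylindole A1, followed by protodesilylation and debenzylation.
- In favour: the methoxy group comes in with a cheap aniline, so its position is not in question. The silyl group is expected to steer the aryl group to C3. A2 should be reachable by Sonogashira alkynylation of a bromide of the type of 8.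
- Against: the alkyne is flanked by a triethylsilyl group and an aryl ring with two ortho methoxy groups, so carbopalladation is likely to be slow and may be overtaken by reduction of A3. The silyl group costs one extra removal step.
- Comparison: on step economy and on certainty of the methoxy position this alternative is better than the chosen plan. On mechanism, the chosen plan forms the ring in a thermal pericyclic event in which the bulky aryl group is remote from the bond-forming termini. The chosen plan also needs no metal insertion next to the hindered core at the ring-forming stage.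

Alternative 2: Here the central benzene ring is the ring that is made. Thermolysis of the 4-alkenyl-4-hydroxycyclobutenone A5 would open the four-membered ring to a dienylketene, whose ketene carbon closes onto the methoxy-bearing vinyl carbon (a Moore-type ring expansion), giving hydroquinone A4 after tautomerisation.
- In favour: it is convergent, it places the two different indoles para by construction, and it avoids both hindered aryl–indole cross-couplings.
- Against: A4 still needs double O-methylation of an air-sensitive hydroquinone and removal of two SEM groups and a benzyl group. Assembling A5 requires adding a metalated, unsymmetrically substituted enol ether to a squarate-derived dione with control of which carbonyl is attacked.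
- Comparison: mechanistically it is the equal of the chosen plan, since both rely on a thermal electrocyclic or cycloaddition cascade driven by aromatisation. It is better at differentiating the two indoles by construction. On step economy it is no shorter, and its end-game has three deprotections against two.

Alternative 3: The cut is through C3–C3a and N1–C7a of the 5-hydroxyindole. Benzylamine A8 and the arylacetaldehyde A7 would form an enamine whose β-carbon adds to p-benzoquinone A9; condensation of nitrogen on the quinone carbonyl (Nenitzescu-type) would give the N,N'-dibenzyl compound A6.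
- In favour: the phenol appears free and needs no protecting group, and the three components are simple.
- Against: the enamine has no acceptor group, so O-attack leading to benzofurans and redox between enamine and quinone are likely to compete. The electron-rich N-benzyl-6-methoxyindole in A7 is itself a nucleophile towards A9. Two N-benzyl groups on indoles would have to be removed under forcing conditions next to a free phenol.
- Comparison: it is better than the chosen plan in that the hydroxyl needs no protection, and the ring-forming step is shorter. The chosen plan is safer in chemoselectivity and in the end-game, where its protecting groups leave under mild conditions.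

Key step: step 11

Assumptions and remarks on the chemistry:
- The nitrogen protecting groups are free to choose. Phenylsulfonyl is used on both nitrogens in place of a tert-butyl carbamate, because a carbamate on an electron-poor pyrrole would not be expected to survive the amide base, the aluminium hydride, the trifluoroacetic acid and the heating that the route needs. The skeletons of 20 and 24 are unchanged.
- 10 is drawn as the E isomer; either geometry serves in step 5.
- In the names below, Ar stands for the 4-[5-benzyloxy-1-(phenylsulfonyl)indol-3-yl]-2,3,5,6-tetramethoxyphenyl group.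

## Route

Step 1
Reactants: 1 1,2,4,5-tetramethoxybenzene
Product: 2 1,4-dibromo-2,3,5,6-tetramethoxybenzene
Conditions: Br2, CH2Cl2, 0 °C to rt
Reagents that add atoms: bromine, BrBr
Why: Electrophilic aromatic bromination; the two remaining ring positions are the only C–H sites and are strongly activated by the flanking methoxy groups, so dibromination is unambiguous.

Step 2
Reactants: 3 5-benzyloxyindole
Product: 5 5-benzyloxy-3-iodo-1-(phenylsulfonyl)indole, via 5-benzyloxy-3-iodoindole 4 (not isolated)
Conditions: I2, KOH, DMF, rt; then PhSO2Cl, 0 °C to rt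
Reagents that add atoms: iodine, II; benzenesulfonyl chloride, O=S(=O)(Cl)c1ccccc1
Why: Iodination of the indolide occurs at C3, the most nucleophilic position; the labile 3-iodoindole is N-sulfonylated in the same flask, which stabilises it and protects nitrogen for the coupling.

Step 3
Reactants: 2 1,4-dibromo-2,3,5,6-tetramethoxybenzene; 5 5-benzyloxy-3-iodo-1-(phenylsulfonyl)indole
Product: 8 5-benzyloxy-3-(4-bromo-2,3,5,6-tetramethoxyphenyl)-1-(phenylsulfonyl)indole, via (4-bromo-2,3,5,6-tetramethoxyphenyl)lithium 6 (not isolated), via (4-bromo-2,3,5,6-tetramethoxyphenyl)zinc chloride 7 (not isolated)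
Conditions: n-BuLi (1 equiv), THF, −78 °C; ZnCl2, −78 °C to rt; then 5, Pd(PPh3)4, THF, 50 °C
Reagents that add atoms: none
Why: Bromine–lithium exchange with one equivalent of n-BuLi should stop at the monolithio arene, which is transmetalated to zinc; Negishi coupling is expected at the C–I bond of 5 much faster than at the doubly ortho-substituted, electron-rich C–Br bonds, so one bromide is kept for step 4.

Step 4
Reactants: 8 5-benzyloxy-3-(4-bromo-2,3,5,6-tetramethoxyphenyl)-1-(phenylsulfonyl)indole; 9 acrylonitrile
Product: 10 (E)-3-Ar-acrylonitrile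
Conditions: Pd2(dba)3, [HP(t-Bu)3]BF4, Cy2NMe, 1,4-dioxane, 100 °C
Reagents that add atoms: none
Why: Heck reaction; the bulky, electron-rich trialkylphosphine allows oxidative addition at the hindered aryl bromide, and insertion of the acceptor alkene followed by β-hydride elimination should give the aryl acrylonitrile.

Step 5
Reactants: 10 (E)-3-Ar-acrylonitrile; 11 tosylmethyl isocyanide
Product: 12 4-Ar-1H-pyrrole-3-carbonitrile
Conditions: NaH, Et2O/DMSO, 0 °C to rt
Reagents that add atoms: none
Why: van Leusen pyrrole synthesis: the isocyanide anion adds to the β-carbon, the nitrile-stabilised anion closes on the isocyanide carbon, and loss of sulfinate with tautomerisation gives the pyrrole; ortho-substituted aryl acrylonitriles are known substrates for this reaction.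

Step 6
Reactants: 12 4-Ar-1H-pyrrole-3-carbonitrile
Product: 13 4-Ar-1-(phenylsulfonyl)pyrrole-3-carbonitrile
Conditions: NaH, PhSO2Cl, THF, 0 °C to rt
Reagents that add atoms: benzenesulfonyl chloride, O=S(=O)(Cl)c1ccccc1
Why: N-sulfonylation of the pyrrolide anion; the sulfonyl group protects nitrogen, acidifies C2–H for step 7 and makes the later pyranone electron-poor, and phenylsulfonyl has no benzylic C–H to compete in the metalation.

Step 7
Reactants: 13 4-Ar-1-(phenylsulfonyl)pyrrole-3-carbonitrile
Product: 15 4-Ar-2-iodo-1-(phenylsulfonyl)pyrrole-3-carbonitrile, via C2-chloromagnesio pyrrole 14 (not isolated)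
Conditions: TMPMgCl·LiCl, THF, −40 °C; then I2, −40 °C to rt
Reagents that add atoms: iodine, II
Why: Directed deprotonative magnesiation; the pyrrole C2–H lies between the sulfonylated nitrogen and the nitrile and is the most acidic C–H in the molecule, the hindered amide base does not add to the nitrile, and iodinolysis of the C–Mg bond gives the 2-iodide.

Step 8
Reactants: 15 4-Ar-2-iodo-1-(phenylsulfonyl)pyrrole-3-carbonitrile; 16 (2-tert-butoxy-2-oxoethyl)zinc bromide, BrZnCH2CO2t-Bu
Product: 17 tert-butyl 2-[4-Ar-3-cyano-1-(phenylsulfonyl)pyrrol-2-yl]acetate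
Conditions: Pd2(dba)3, XPhos, THF, rt to 50 °C
Reagents that add atoms: none
Why: Palladium-catalysed α-arylation of a zinc ester enolate (Reformatsky reagent) with a heteroaryl iodide, a Negishi-type coupling that tolerates nitriles and sulfonamides and forms the C2–CH2 bond without strong base.

Step 9
Reactants: 17 tert-butyl 2-[4-Ar-3-cyano-1-(phenylsulfonyl)pyrrol-2-yl]acetate
Product: 18 tert-butyl 2-[4-Ar-3-formyl-1-(phenylsulfonyl)pyrrol-2-yl]acetate
Conditions: i-Bu2AlH, CH2Cl2, −78 °C; aq. tartaric acid, 0 °C
Reagents that add atoms: water, O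
Why: Partial reduction of a nitrile: hydroalumination gives an N-aluminoaldimine that is stable at −78 °C and is hydrolysed to the aldehyde on work-up, while the bulky tert-butyl ester is expected to react much more slowly at this temperature.

Step 10
Reactants: 18 tert-butyl 2-[4-Ar-3-formyl-1-(phenylsulfonyl)pyrrol-2-yl]acetate
Product: 20 3-Ar-1-(phenylsulfonyl)pyrano[4,3-b]pyrrol-6(1H)-one, via formyl acid 19 (not isolated)
Conditions: CF3CO2H/CH2Cl2, anisole, 0 °C to rt; evaporate; then Ac2O, 90 °C
Reagents that add atoms: none
Why: Acidolysis of the tert-butyl ester, then cyclodehydration of the ortho-formyl heteroarylacetic acid with Ac2O (mixed anhydride, bonding of carboxyl oxygen to the formyl carbon, loss of acetic acid), the established entry to 2-benzopyran-3-ones and to pyrano-fused indolones and pyrrolones; 20 is an o-quinoid diene and should be used at once.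

Step 11
Reactants: 20 3-Ar-1-(phenylsulfonyl)pyrano[4,3-b]pyrrol-6(1H)-one; 21 1,1-dimethoxyethene
Product: 24 5-benzyloxy-3-{2,3,5,6-tetramethoxy-4-[6-methoxy-1-(phenylsulfonyl)indol-3-yl]phenyl}-1-(phenylsulfonyl)indole, via bridged lactone cycloadduct 22 (not isolated), via 6,6-dimethoxy-5,6-dihydroindole 23 (not isolated)
Conditions: 21 (excess), toluene, 100 °C, sealed tube
Reagents that add atoms: none
Why: The o-quinoid pyranone 20 should act as an electron-poor diene towards the electron-rich alkene 21 in a [4+2] cycloaddition across C4 and C7, giving the bridged lactone 22 and restoring the aromatic pyrrole. Cycloreversion then expels CO2 to give 23, and loss of methanol from C5–H and C6–OMe aromatises the new ring to the 6-methoxyindole. The closest known reaction types are the cycloaddition–decarboxylation–elimination of 2-pyranones with ketene acetals to give aryl methyl ethers, and the cycloaddition–decarboxylation of pyrano-fused pyrroles and indoles with alkynes; this is a known reaction type applied to a new pairing. The benzo ring is closed by an intermolecular cycloaddition that forms C4–C5 and C6–C7 in one suprafacial event, and the six-membered carbocycle survives extrusion of the O–C(=O) bridge. The two bridgehead centres of 22 are racemic, tied to each other by the bicycle, and erased when CO2 and methanol leave, so no stereocentre remains. The step needs one orientation: the nucleophilic CH2 of 21 must bond to C4, the oxygen-bearing and most electrophilic diene terminus, so that the acetal carbon bonds to C7 and becomes C6. This follows the polarisation seen with 2-pyranones and is reinforced by the N-sulfonyl group, which damps donation from nitrogen into the C7a=C7–C6=O unit. The gain of pyrrole aromaticity on cycloaddition should favour addition across the diene over attack of 21 at the lactone carbonyl.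

Step 12
Reactants: 24 5-benzyloxy-3-{2,3,5,6-tetramethoxy-4-[6-methoxy-1-(phenylsulfonyl)indol-3-yl]phenyl}-1-(phenylsulfonyl)indole
Product: 25 5-benzyloxy-3-[2,3,5,6-tetramethoxy-4-(6-methoxy-1H-indol-3-yl)phenyl]-1H-indole
Conditions: Mg, MeOH/THF, rt, sonication
Reagents that add atoms: none
Why: Reductive cleavage of N-sulfonyl azoles by electron transfer from magnesium in methanol should remove both sulfonyl groups while aryl methyl ethers and the benzyl ether are inert; doing this before debenzylation avoids exposing a free 5-hydroxyindole to basic conditions.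

Step 13
Reactants: 25 5-benzyloxy-3-[2,3,5,6-tetramethoxy-4-(6-methoxy-1H-indol-3-yl)phenyl]-1H-indole
Product: 26 3-[2,3,5,6-tetramethoxy-4-(6-methoxy-1H-indol-3-yl)phenyl]-1H-indol-5-ol (target)
Conditions: H2 (1 atm), Pd/C, EtOAc/MeOH, rt
Reagents that add atoms: none
Why: Catalytic hydrogenolysis of the benzyl aryl ether under neutral conditions; the indole rings and methyl ethers are not expected to be reduced at ambient pressure, and the air-sensitive 5-hydroxyindole is set free only in the last step.

## Compound list

1 | 1,2,4,5-tetramethoxybenzene | COc1cc(OC)c(OC)cc1OC | starting material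
2 | 1,4-dibromo-2,3,5,6-tetramethoxybenzene | COc1c(Br)c(OC)c(OC)c(Br)c1OC | intermediate
3 | 5-benzyloxyindole | c1ccc(COc2ccc3[nH]ccc3c2)cc1 | starting material
4 | 5-benzyloxy-3-iodoindole | Ic1c[nH]c2ccc(OCc3ccccc3)cc12 | intermediate (not isolated)
5 | 5-benzyloxy-3-iodo-1-(phenylsulfonyl)indole | O=S(=O)(c1ccccc1)n1cc(I)c2cc(OCc3ccccc3)ccc21 | intermediate
6 | (4-bromo-2,3,5,6-tetramethoxyphenyl)lithium | [Li]c1c(OC)c(OC)c(Br)c(OC)c1OC | intermediate (not isolated)
7 | (4-bromo-2,3,5,6-tetramethoxyphenyl)zinc chloride | Cl[Zn]c1c(OC)c(OC)c(Br)c(OC)c1OC | intermediate (not isolated)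
8 | 5-benzyloxy-3-(4-bromo-2,3,5,6-tetramethoxyphenyl)-1-(phenylsulfonyl)indole | COc1c(Br)c(OC)c(OC)c(-c2cn(S(=O)(=O)c3ccccc3)c3ccc(OCc4ccccc4)cc23)c1OC | intermediate
9 | acrylonitrile | C=CC#N | starting material
10 | (E)-3-{4-[5-benzyloxy-1-(phenylsulfonyl)indol-3-yl]-2,3,5,6-tetramethoxyphenyl}acrylonitrile | N#C/C=C/c1c(OC)c(OC)c(-c2cn(S(=O)(=O)c3ccccc3)c3ccc(OCc4ccccc4)cc23)c(OC)c1OC | intermediate
11 | tosylmethyl isocyanide | Cc1ccc(S(=O)(=O)C[N+]#[C-])cc1 | starting material
12 | 4-{4-[5-benzyloxy-1-(phenylsulfonyl)indol-3-yl]-2,3,5,6-tetramethoxyphenyl}-1H-pyrrole-3-carbonitrile | N#Cc1c[nH]cc1-c1c(OC)c(OC)c(-c2cn(S(=O)(=O)c3ccccc3)c3ccc(OCc4ccccc4)cc23)c(OC)c1OC | intermediate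
13 | 4-Ar-1-(phenylsulfonyl)pyrrole-3-carbonitrile | N#Cc1cn(S(=O)(=O)c2ccccc2)cc1-c1c(OC)c(OC)c(-c2cn(S(=O)(=O)c3ccccc3)c3ccc(OCc4ccccc4)cc23)c(OC)c1OC | intermediate
14 | 4-Ar-2-(chloromagnesio)-1-(phenylsulfonyl)pyrrole-3-carbonitrile | N#Cc1c([Mg]Cl)n(S(=O)(=O)c2ccccc2)cc1-c1c(OC)c(OC)c(-c2cn(S(=O)(=O)c3ccccc3)c3ccc(OCc4ccccc4)cc23)c(OC)c1OC | intermediate (not isolated)
15 | 4-Ar-2-iodo-1-(phenylsulfonyl)pyrrole-3-carbonitrile | N#Cc1c(I)n(S(=O)(=O)c2ccccc2)cc1-c1c(OC)c(OC)c(-c2cn(S(=O)(=O)c3ccccc3)c3ccc(OCc4ccccc4)cc23)c(OC)c1OC | intermediate
16 | (2-tert-butoxy-2-oxoethyl)zinc bromide, BrZnCH2CO2t-Bu | CC(C)(C)OC(=O)C[Zn]Br | starting material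
17 | tert-butyl 2-[4-Ar-3-cyano-1-(phenylsulfonyl)pyrrol-2-yl]acetate | CC(C)(C)OC(=O)Cc1c(C#N)c(-c2c(OC)c(OC)c(-c3cn(S(=O)(=O)c4ccccc4)c4ccc(OCc5ccccc5)cc34)c(OC)c2OC)cn1S(=O)(=O)c1ccccc1 | intermediate
18 | tert-butyl 2-[4-Ar-3-formyl-1-(phenylsulfonyl)pyrrol-2-yl]acetate | CC(C)(C)OC(=O)Cc1c(C=O)c(-c2c(OC)c(OC)c(-c3cn(S(=O)(=O)c4ccccc4)c4ccc(OCc5ccccc5)cc34)c(OC)c2OC)cn1S(=O)(=O)c1ccccc1 | intermediate
19 | 2-[4-Ar-3-formyl-1-(phenylsulfonyl)pyrrol-2-yl]acetic acid | O=Cc1c(CC(=O)O)n(S(=O)(=O)c2ccccc2)cc1-c1c(OC)c(OC)c(-c2cn(S(=O)(=O)c3ccccc3)c3ccc(OCc4ccccc4)cc23)c(OC)c1OC | intermediate (not isolated)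
20 | 3-{4-[5-benzyloxy-1-(phenylsulfonyl)indol-3-yl]-2,3,5,6-tetramethoxyphenyl}-1-(phenylsulfonyl)pyrano[4,3-b]pyrrol-6(1H)-one | O=C1C=C2N(S(=O)(=O)c3ccccc3)C=C(c3c(OC)c(OC)c(-c4cn(S(=O)(=O)c5ccccc5)c5ccc(OCc6ccccc6)cc45)c(OC)c3OC)C2=CO1 | intermediate (key-step precursor)
21 | 1,1-dimethoxyethene | C=C(OC)OC | starting material
22 | bridged lactone cycloadduct, racemic (one enantiomer drawn): 8,8-dimethoxy-2-oxabicyclo[2.2.2]octan-3-one whose C5–C6 bond is the C2–C3 bond of the 4-Ar-1-(phenylsulfonyl)pyrrole, C5 being the carbon next to nitrogen | O=C1O[C@@H]2CC(OC)(OC)[C@H]1c1n(S(=O)(=O)c3ccccc3)cc(-c3c(OC)c(OC)c(-c4cn(S(=O)(=O)c5ccccc5)c5ccc(OCc6ccccc6)cc45)c(OC)c3OC)c12 | intermediate (not isolated)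
23 | 3-Ar-6,6-dimethoxy-1-(phenylsulfonyl)-5,6-dihydro-1H-indole | COC1(OC)CC=C2C(c3c(OC)c(OC)c(-c4cn(S(=O)(=O)c5ccccc5)c5ccc(OCc6ccccc6)cc45)c(OC)c3OC)=CN(S(=O)(=O)c3ccccc3)C2=C1 | intermediate (not isolated)
24 | 5-benzyloxy-3-{2,3,5,6-tetramethoxy-4-[6-methoxy-1-(phenylsulfonyl)indol-3-yl]phenyl}-1-(phenylsulfonyl)indole | COc1ccc2c(-c3c(OC)c(OC)c(-c4cn(S(=O)(=O)c5ccccc5)c5ccc(OCc6ccccc6)cc45)c(OC)c3OC)cn(S(=O)(=O)c3ccccc3)c2c1 | intermediate (key-step product)
25 | 5-benzyloxy-3-[2,3,5,6-tetramethoxy-4-(6-methoxy-1H-indol-3-yl)phenyl]-1H-indole | COc1ccc2c(-c3c(OC)c(OC)c(-c4c[nH]c5ccc(OCc6ccccc6)cc45)c(OC)c3OC)c[nH]c2c1 | intermediate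
26 | 3-[2,3,5,6-tetramethoxy-4-(6-methoxy-1H-indol-3-yl)phenyl]-1H-indol-5-ol | COc1ccc2c(-c3c(OC)c(OC)c(-c4c[nH]c5ccc(O)cc45)c(OC)c3OC)c[nH]c2c1 | target

## Step count and least certain steps

Total step count: 13. Longest linear sequence: 12 steps (from 1 through steps 1 and 3 to 13, or from 3 through steps 2 to 13).

Step 11 (key step). The most likely failures are addition in the reverse orientation, which would put the methoxy group on C5, and consumption of the o-quinoid diene by self-dimerisation or by attack of the ketene acetal at the lactone carbonyl before cycloaddition. The fallback abandons ring construction for this indole and sets out from 8. 6-Methoxyindole F1 would be iodinated and N-sulfonylated as in step 2 to 3-iodo-6-methoxy-1-(phenylsulfonyl)indole F2, and Miyaura borylation (B2pin2, Pd(dppf)Cl2, KOAc, dioxane) would give 6-methoxy-1-(phenylsulfonyl)-3-(4,4,5,5-tetramethyl-1,3,2-dioxaborolan-2-yl)indole F3. Suzuki–Miyaura coupling of F3 with the hindered bromide 8 (Pd(OAc)2, SPhos, K3PO4, toluene/water) would come back to the route at 24.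

Step 10. The o-quinoid pyranone may oligomerise while Ac2O is removed, or reopen on handling, because the sulfonyl group takes away the stabilising donation from nitrogen. The fallback sets out from 18 and comes back at 24 without isolating the diene. Crude 19 would be dehydrated through its arylketene with 2-chloro-1-methylpyridinium iodide and Et3N in CH2Cl2/toluene in the presence of excess 21, so that 20 is trapped by cycloaddition as it forms. This fallback makes no compound outside the list (F0).

Step 9. Chemoselectivity may be lost, with hydride attacking the ester carbonyl or reducing the aldimine further before hydrolysis. The fallback sets out from 17 and lets the carboxyl group protect itself. Trifluoroacetic acid would first give 2-[4-Ar-3-cyano-1-(phenylsulfonyl)pyrrol-2-yl]acetic acid F4. Excess i-Bu2AlH at low temperature would then convert the acid to an unreactive aluminium carboxylate and reduce only the nitrile, coming back to the route at 19, which is cyclised with Ac2O as in step 10.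

Step 4. Oxidative addition at the bromide flanked by two methoxy groups may be slow, so that hydrodebromination or catalyst decay wins. The fallback makes the alkene by olefination and attaches the indole afterwards, setting out from 2. The lithio arene 6 would be quenched with DMF to give 4-bromo-2,3,5,6-tetramethoxybenzaldehyde F5, and Horner–Wadsworth–Emmons reaction with diethyl cyanomethylphosphonate and NaH would give (E)-3-(4-bromo-2,3,5,6-tetramethoxyphenyl)acrylonitrile F6. Iodide 5 would be borylated (B2pin2, Pd(dppf)Cl2, KOAc) to 5-benzyloxy-1-(phenylsulfonyl)-3-(4,4,5,5-tetramethyl-1,3,2-dioxaborolan-2-yl)indole F7. Suzuki–Miyaura coupling of F6 with F7 would come back to the route at 10.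

Step 7. Site-selectivity of the deprotonation may be lost, the amide base also metalating C2–H of the sulfonylindole and giving a mixture of iodides. The fallback functionalises the pyrrole before the indole is present, setting out from F6 of the preceding fallback. Reaction with 11 and NaH would give 4-(4-bromo-2,3,5,6-tetramethoxyphenyl)-1H-pyrrole-3-carbonitrile F8, and N-sulfonylation would give 4-(4-bromo-2,3,5,6-tetramethoxyphenyl)-1-(phenylsulfonyl)pyrrole-3-carbonitrile F9. Magnesiation and iodination as in step 7, now with a single sulfonyl-activated ring, would give 4-(4-bromo-2,3,5,6-tetramethoxyphenyl)-2-iodo-1-(phenylsulfonyl)pyrrole-3-carbonitrile F10. Coupling with 16 at the C–I bond would give tert-butyl 2-[4-(4-bromo-2,3,5,6-tetramethoxyphenyl)-3-cyano-1-(phenylsulfonyl)pyrrol-2-yl]acetate F11. Suzuki–Miyaura coupling of F11 with F7 would come back to the route at 17.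

## Further compounds

F1 | step 11 | 6-methoxyindole (purchased) | COc1ccc2cc[nH]c2c1
F2 | step 11 | 3-iodo-6-methoxy-1-(phenylsulfonyl)indole | COc1ccc2c(I)cn(S(=O)(=O)c3ccccc3)c2c1
F3 | step 11 | 6-methoxy-1-(phenylsulfonyl)-3-(4,4,5,5-tetramethyl-1,3,2-dioxaborolan-2-yl)indole | COc1ccc2c(B3OC(C)(C)C(C)(C)O3)cn(S(=O)(=O)c3ccccc3)c2c1
F0 | step 10 | none | none
F4 | step 9 | 2-[4-Ar-3-cyano-1-(phenylsulfonyl)pyrrol-2-yl]acetic acid | N#Cc1c(CC(=O)O)n(S(=O)(=O)c2ccccc2)cc1-c1c(OC)c(OC)c(-c2cn(S(=O)(=O)c3ccccc3)c3ccc(OCc4ccccc4)cc23)c(OC)c1OC
F5 | step 4 | 4-bromo-2,3,5,6-tetramethoxybenzaldehyde | COc1c(Br)c(OC)c(OC)c(C=O)c1OC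
F6 | step 4 | (E)-3-(4-bromo-2,3,5,6-tetramethoxyphenyl)acrylonitrile | N#C/C=C/c1c(OC)c(OC)c(Br)c(OC)c1OC
F7 | step 4 | 5-benzyloxy-1-(phenylsulfonyl)-3-(4,4,5,5-tetramethyl-1,3,2-dioxaborolan-2-yl)indole | O=S(=O)(c1ccccc1)n1cc(B2OC(C)(C)C(C)(C)O2)c2cc(OCc3ccccc3)ccc21
F8 | step 7 | 4-(4-bromo-2,3,5,6-tetramethoxyphenyl)-1H-pyrrole-3-carbonitrile | N#Cc1c[nH]cc1-c1c(OC)c(OC)c(Br)c(OC)c1OC
F9 | step 7 | 4-(4-bromo-2,3,5,6-tetramethoxyphenyl)-1-(phenylsulfonyl)pyrrole-3-carbonitrile | N#Cc1cn(S(=O)(=O)c2ccccc2)cc1-c1c(OC)c(OC)c(Br)c(OC)c1OC
F10 | step 7 | 4-(4-bromo-2,3,5,6-tetramethoxyphenyl)-2-iodo-1-(phenylsulfonyl)pyrrole-3-carbonitrile | N#Cc1c(I)n(S(=O)(=O)c2ccccc2)cc1-c1c(OC)c(OC)c(Br)c(OC)c1OC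
F11 | step 7 | tert-butyl 2-[4-(4-bromo-2,3,5,6-tetramethoxyphenyl)-3-cyano-1-(phenylsulfonyl)pyrrol-2-yl]acetate | CC(C)(C)OC(=O)Cc1c(C#N)c(-c2c(OC)c(OC)c(Br)c(OC)c2OC)cn1S(=O)(=O)c1ccccc1
A1 | alternative 1 | 5-benzyloxy-3-[2,3,5,6-tetramethoxy-4-(6-methoxy-2-triethylsilylindol-3-yl)phenyl]indole | CC[Si](CC)(CC)c1[nH]c2cc(OC)ccc2c1-c1c(OC)c(OC)c(-c2c[nH]c3ccc(OCc4ccccc4)cc23)c(OC)c1OC
A2 | alternative 1 | 5-benzyloxy-3-[2,3,5,6-tetramethoxy-4-(triethylsilylethynyl)phenyl]indole | CC[Si](CC)(CC)C#Cc1c(OC)c(OC)c(-c2c[nH]c3ccc(OCc4ccccc4)cc23)c(OC)c1OC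
A3 | alternative 1 | 2-iodo-5-methoxyaniline | COc1ccc(I)c(N)c1
A4 | alternative 2 | 2-(N-SEM-6-methoxyindol-3-yl)-5-(N-SEM-5-benzyloxyindol-3-yl)-3,6-dimethoxybenzene-1,4-diol | Oc1c(-c2cn(COCC[Si](C)(C)C)c3cc(OC)ccc23)c(OC)c(O)c(-c2cn(COCC[Si](C)(C)C)c3ccc(OCc4ccccc4)cc23)c1OC
A5 | alternative 2 | 4-hydroxy-3-methoxy-2-(N-SEM-6-methoxyindol-3-yl)-4-[(E)-2-methoxy-1-(N-SEM-5-benzyloxyindol-3-yl)vinyl]cyclobut-2-enone, racemic at C4 | CO/C=C(\c1cn(COCC[Si](C)(C)C)c2ccc(OCc3ccccc3)cc12)C1(O)C(OC)=C(c2cn(COCC[Si](C)(C)C)c3cc(OC)ccc23)C1=O
A6 | alternative 3 | 1-benzyl-3-[4-(1-benzyl-6-methoxyindol-3-yl)-2,3,5,6-tetramethoxyphenyl]indol-5-ol | COc1ccc2c(-c3c(OC)c(OC)c(-c4cn(Cc5ccccc5)c5ccc(O)cc45)c(OC)c3OC)cn(Cc3ccccc3)c2c1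
A7 | alternative 3 | 2-[4-(1-benzyl-6-methoxyindol-3-yl)-2,3,5,6-tetramethoxyphenyl]acetaldehyde | COc1ccc2c(-c3c(OC)c(OC)c(CC=O)c(OC)c3OC)cn(Cc3ccccc3)c2c1
A8 | alternative 3 | benzylamine | NCc1ccccc1
A9 | alternative 3 | p-benzoquinone | O=C1C=CC(=O)C=C1
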